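**Plan**
The target is read as (3Z,4S)-3-(3,4-dihydroxy-5-methoxybenzylidene)-4-(4-hydroxy-3-methoxybenzyl)oxolan-2-one; the aryl group is cis to the lactone carbonyl.
The retrosynthesis cuts the lactone bonds C2(=O)–C3 and C5H2–C4 together, after raising the ring to a 2-ethoxyfuran. The C2–O1–C5 triad of the lactone is then the C5(OEt)–O1–C2(H) triad of 5-ethoxy-4-methyloxazole, and C3, C4 and the benzylidene carbon are the triple bond and carbonyl of a 1,4-diaryl ynone.
Forward: aryl propyne and aryl aldehyde are joined to the ynone; an oxazole–alkyne Diels–Alder/retro-Diels–Alder reaction (loss of acetonitrile) makes the furan, the only ring formed; hydrolysis unmasks the 3-aroylbutenolide.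
Stereochemistry: Corey–Bakshi–Shibata reduction of the activating ketone sets an (S)-carbinol. A Mitsunobu/allylic diazene retro-ene sequence transfers it to C4 (S), fixes the Z double bond through allylic 1,3-strain and removes the helper oxygen.
Global debenzylation ends the route.

Key step: step 6

Remark: in step 8 the twisted 2-oxo-2,5-dihydrofuran-3-yl group is assumed to act as the larger ketone substituent in the oxazaborolidine model; whichever catalyst enantiomer delivers the (S)-carbinol is used.

Step 1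
Reactants: 1 4-(benzyloxy)-3-methoxybenzyl alcohol
Product: 2 1-(benzyloxy)-4-(bromomethyl)-2-methoxybenzene
Conditions: PBr3 (0.4 equiv), Et2O, 0 °C
Reagents that add atoms: phosphorus tribromide BrP(Br)Br
Why: Standard conversion of an electron-rich benzylic alcohol into its bromide through the bromophosphite; no stereocentre is involved.

Step 2
Reactants: 2 1-(benzyloxy)-4-(bromomethyl)-2-methoxybenzene
Product: 3 1-(benzyloxy)-2-methoxy-4-(prop-2-yn-1-yl)benzene
Conditions: HC≡CMgBr (3 equiv), CuBr (10 mol %), THF, 0 → 50 °C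
Reagents that add atoms: ethynylmagnesium bromide C#C[Mg]Br
Why: Copper-catalysed coupling of an alkynyl Grignard reagent with a benzylic bromide; the excess of Grignard reagent should suppress double benzylation, and a neutral work-up avoids propargyl-to-allenyl isomerisation.

Step 3
Reactants: 4 3,4-dihydroxy-5-methoxybenzaldehyde
Product: 5 3,4-bis(benzyloxy)-5-methoxybenzaldehyde
Conditions: BnBr (2.3 equiv), K2CO3, DMF, 60 °C
Reagents that add atoms: benzyl bromide BrCc1ccccc1
Why: Williamson etherification of both phenols; benzyl ethers should survive the organolithium, heat, aqueous acid, borane and Mitsunobu conditions that follow.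

Step 4
Reactants: 3 1-(benzyloxy)-2-methoxy-4-(prop-2-yn-1-yl)benzene, 5 3,4-bis(benzyloxy)-5-methoxybenzaldehyde
Product: 7 (±)-1-[3,4-bis(benzyloxy)-5-methoxyphenyl]-4-[4-(benzyloxy)-3-methoxyphenyl]but-2-yn-1-ol, via lithium acetylide 6 (not isolated)
Conditions: n-BuLi (1.0 equiv), THF, −78 °C; then 5, −78 → 0 °C; aq. NH4Cl
Reagents that add atoms: none
Why: The sp C–H is far more acidic than the benzylic propargylic CH2, so one equivalent of base gives the acetylide, which adds 1,2 to the aromatic aldehyde; the carbinol is racemic and is oxidised in the next step.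

Step 5
Reactants: 7 (±)-1-[3,4-bis(benzyloxy)-5-methoxyphenyl]-4-[4-(benzyloxy)-3-methoxyphenyl]but-2-yn-1-ol
Product: 8 1-[3,4-bis(benzyloxy)-5-methoxyphenyl]-4-[4-(benzyloxy)-3-methoxyphenyl]but-2-yn-1-one
Conditions: MnO2 (activated, 15 equiv), CH2Cl2, 23 °C
Reagents that add atoms: none
Why: Neutral heterogeneous oxidation of a benzylic propargylic alcohol to the ynone, without any base that could isomerise the skipped ynone to the allenyl ketone.

Step 6
Reactants: 8 1-[3,4-bis(benzyloxy)-5-methoxyphenyl]-4-[4-(benzyloxy)-3-methoxyphenyl]but-2-yn-1-one, 9 5-ethoxy-4-methyl-1,3-oxazole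
Product: 11 [3,4-bis(benzyloxy)-5-methoxyphenyl]{4-[4-(benzyloxy)-3-methoxybenzyl]-2-ethoxyfuran-3-yl}methanone, via 7-oxa-2-azabicyclo[2.2.1]heptadiene cycloadduct 10 (not isolated)
Conditions: 9 (3 equiv), PhMe, 110 °C, sealed tube
Reagents that add atoms: none
Why: The electron-rich 2-azadiene of the oxazole (C2=N3–C4=C5, raised in energy by the 5-ethoxy group) should add across the ynone triple bond in a normal-demand Diels–Alder reaction to give the 7-oxa-2-azanorbornadiene 10, which at the same temperature undergoes a retro-Diels–Alder reaction that expels acetonitrile (N3 and C4 with its methyl group) and leaves the aromatic 2-ethoxyfuran. The closest known reaction type is the Kondrat'eva oxazole cycloaddition in its alkyne version, the established way from 5-alkoxyoxazoles and acetylenic esters or ketones to 2-alkoxyfurans, which are masked butenolides. The five-membered oxygen ring of the target is closed by this cycloaddition–cycloreversion pair, a formal [3+2] union of the C2–O1–C5 unit of the oxazole with the two alkyne carbons, in which furan C2(OEt)–C3 and C5(H)–C4 are formed together. No lasting stereocentre is created, because the two bridgehead centres of 10 become sp2 in the furan. The step needs regiocontrol, with the acyl-bearing alkyne carbon bonding to C5(OEt): the largest HOMO coefficient of the diene lies on C2, remote from the alkoxy donor, and pairs with the β-carbon of the ynone, the same orientation that places the acceptor group next to the hydroxyl in pyridines made from 5-alkoxyoxazoles and acrylic dienophiles. Chemoselectivity follows from the ketone, which activates only this triple bond and is kept as the carbon that later becomes the benzylidene CH.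

Step 7
Reactants: 11 [3,4-bis(benzyloxy)-5-methoxyphenyl]{4-[4-(benzyloxy)-3-methoxybenzyl]-2-ethoxyfuran-3-yl}methanone
Product: 12 3-[3,4-bis(benzyloxy)-5-methoxybenzoyl]-4-[4-(benzyloxy)-3-methoxybenzyl]furan-2(5H)-one
Conditions: 2 M aq. HCl, THF, 40 °C
Reagents that add atoms: water O
Why: Hydrolysis of a 2-alkoxyfuran (cyclic ketene acetal) to a butenolide: protonation at C5, capture of the C2 dioxocarbenium ion by water and loss of ethanol should give the 2(5H)-furanone tautomer that is conjugated with both carbonyl groups.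

Step 8
Reactants: 12 3-[3,4-bis(benzyloxy)-5-methoxybenzoyl]-4-[4-(benzyloxy)-3-methoxybenzyl]furan-2(5H)-one
Product: 13 3-{(S)-[3,4-bis(benzyloxy)-5-methoxyphenyl](hydroxy)methyl}-4-[4-(benzyloxy)-3-methoxybenzyl]furan-2(5H)-one
Conditions: Me-CBS oxazaborolidine [1-methyl-3,3-diphenyltetrahydro-1H,3H-pyrrolo[1,2-c][1,3,2]oxazaborole] (20 mol %, enantiomer required for the (S)-carbinol), catecholborane (1.8 equiv), PhMe, −78 → −40 °C; MeOH, pH 7 buffer
Reagents that add atoms: none
Why: Corey–Bakshi–Shibata reduction, in which the oxazaborolidine–borane complex binds the ketone anti to its larger substituent and delivers hydride to one face, with 1,2-reduction expected to outrun conjugate reduction at low temperature; the (S)-carbinol is set by the catalyst.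

Step 9
Reactants: 13 3-{(S)-[3,4-bis(benzyloxy)-5-methoxyphenyl](hydroxy)methyl}-4-[4-(benzyloxy)-3-methoxybenzyl]furan-2(5H)-one
Product: 16 (3Z,4S)-3-[3,4-bis(benzyloxy)-5-methoxybenzylidene]-4-[4-(benzyloxy)-3-methoxybenzyl]dihydrofuran-2(3H)-one, via Mitsunobu sulfonylhydrazide 14 (not isolated), via allylic diazene 15 (not isolated)
Conditions: 2-O2NC6H4SO2NHNH2, PPh3, DEAD, N-methylmorpholine, −30 °C, 2 h; then 23 °C
Reagents that add atoms: none
Why: Mitsunobu displacement by the sulfonamide N–H of o-nitrobenzenesulfonylhydrazide should invert the carbinol to the (R)-hydrazide 14, loss of the sulfinic acid gives the allylic diazene 15, and its concerted retro-ene rearrangement (reductive 1,3-transposition of an allylic alcohol) delivers the N–H hydrogen suprafacially to C4 while N2 leaves; the benzyl group on C4 forces the carbinol C–H into the plane of the double bond (allylic 1,3-strain), so the aryl group should end cis to the lactone carbonyl (Z) and the hydrogen should enter the face that gives 4S.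

Step 10
Reactants: 16 (3Z,4S)-3-[3,4-bis(benzyloxy)-5-methoxybenzylidene]-4-[4-(benzyloxy)-3-methoxybenzyl]dihydrofuran-2(3H)-one
Product: 17 (3Z,4S)-3-(3,4-dihydroxy-5-methoxybenzylidene)-4-(4-hydroxy-3-methoxybenzyl)dihydrofuran-2(3H)-one
Conditions: BCl3 (1 M in CH2Cl2), C6HMe5, CH2Cl2, −78 °C; MeOH/H2O work-up
Reagents that add atoms: none
Why: BCl3 cleaves aryl benzyl ethers at −78 °C while pentamethylbenzene traps the benzyl cations as a non-basic scavenger; the lactone, the aryl methyl ethers, the Z double bond and the C4 stereocentre should be untouched.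

**Compound list**
1 | 4-(benzyloxy)-3-methoxybenzyl alcohol | COc1cc(CO)ccc1OCc1ccccc1 | starting material
2 | 1-(benzyloxy)-4-(bromomethyl)-2-methoxybenzene | COc1cc(CBr)ccc1OCc1ccccc1 | intermediate
3 | 1-(benzyloxy)-2-methoxy-4-(prop-2-yn-1-yl)benzene | COc1cc(CC#C)ccc1OCc1ccccc1 | intermediate
4 | 3,4-dihydroxy-5-methoxybenzaldehyde | COc1cc(C=O)cc(O)c1O | starting material
5 | 3,4-bis(benzyloxy)-5-methoxybenzaldehyde | COc1cc(C=O)cc(OCc2ccccc2)c1OCc1ccccc1 | intermediate
6 | {3-[4-(benzyloxy)-3-methoxyphenyl]prop-1-yn-1-yl}lithium | COc1cc(CC#C[Li])ccc1OCc1ccccc1 | intermediate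
7 | (±)-1-[3,4-bis(benzyloxy)-5-methoxyphenyl]-4-[4-(benzyloxy)-3-methoxyphenyl]but-2-yn-1-ol | COc1cc(CC#CC(O)c2cc(OC)c(OCc3ccccc3)c(OCc3ccccc3)c2)ccc1OCc1ccccc1 | intermediate
8 | 1-[3,4-bis(benzyloxy)-5-methoxyphenyl]-4-[4-(benzyloxy)-3-methoxyphenyl]but-2-yn-1-one | COc1cc(CC#CC(=O)c2cc(OC)c(OCc3ccccc3)c(OCc3ccccc3)c2)ccc1OCc1ccccc1 | intermediate
9 | 5-ethoxy-4-methyl-1,3-oxazole | CCOc1ocnc1C | starting material
10 | (±)-{6-[4-(benzyloxy)-3-methoxybenzyl]-4-ethoxy-3-methyl-7-oxa-2-azabicyclo[2.2.1]hepta-2,5-dien-5-yl}[3,4-bis(benzyloxy)-5-methoxyphenyl]methanone | CCOC12OC(N=C1C)C(Cc1ccc(OCc3ccccc3)c(OC)c1)=C2C(=O)c1cc(OC)c(OCc2ccccc2)c(OCc2ccccc2)c1 | intermediate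
11 | [3,4-bis(benzyloxy)-5-methoxyphenyl]{4-[4-(benzyloxy)-3-methoxybenzyl]-2-ethoxyfuran-3-yl}methanone | CCOc1occ(Cc2ccc(OCc3ccccc3)c(OC)c2)c1C(=O)c1cc(OC)c(OCc2ccccc2)c(OCc2ccccc2)c1 | intermediate
12 | 3-[3,4-bis(benzyloxy)-5-methoxybenzoyl]-4-[4-(benzyloxy)-3-methoxybenzyl]furan-2(5H)-one | O=C1OCC(Cc2ccc(OCc3ccccc3)c(OC)c2)=C1C(=O)c1cc(OC)c(OCc2ccccc2)c(OCc2ccccc2)c1 | intermediate
13 | 3-{(S)-[3,4-bis(benzyloxy)-5-methoxyphenyl](hydroxy)methyl}-4-[4-(benzyloxy)-3-methoxybenzyl]furan-2(5H)-one | O=C1OCC(Cc2ccc(OCc3ccccc3)c(OC)c2)=C1[C@@H](O)c1cc(OC)c(OCc2ccccc2)c(OCc2ccccc2)c1 | intermediate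
14 | N-{(R)-[3,4-bis(benzyloxy)-5-methoxyphenyl]{4-[4-(benzyloxy)-3-methoxybenzyl]-2-oxo-2,5-dihydrofuran-3-yl}methyl}-2-nitrobenzenesulfonohydrazide | O=C1OCC(Cc2ccc(OCc3ccccc3)c(OC)c2)=C1[C@H](N(N)S(=O)(=O)c1ccccc1[N+](=O)[O-])c1cc(OC)c(OCc2ccccc2)c(OCc2ccccc2)c1 | intermediate
15 | 3-{(R)-[3,4-bis(benzyloxy)-5-methoxyphenyl](diazenyl)methyl}-4-[4-(benzyloxy)-3-methoxybenzyl]furan-2(5H)-one | O=C1OCC(Cc2ccc(OCc3ccccc3)c(OC)c2)=C1[C@H](N=N)c1cc(OC)c(OCc2ccccc2)c(OCc2ccccc2)c1 | intermediate
16 | (3Z,4S)-3-[3,4-bis(benzyloxy)-5-methoxybenzylidene]-4-[4-(benzyloxy)-3-methoxybenzyl]dihydrofuran-2(3H)-one | COc1cc(C[C@@H]2COC(=O)/C2=C\c2cc(OCc3ccccc3)c(OCc3ccccc3)c(OC)c2)ccc1OCc1ccccc1 | intermediate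
17 | (3Z,4S)-3-(3,4-dihydroxy-5-methoxybenzylidene)-4-(4-hydroxy-3-methoxybenzyl)dihydrofuran-2(3H)-one | COc1cc(C[C@@H]2COC(=O)/C2=C\c2cc(O)c(O)c(OC)c2)ccc1O | target

**Step count**
Total steps: 10. Longest linear sequence: 9 steps (1 → 2 → 3 → 7 → 8 → 11 → 12 → 13 → 16 → 17).

**Steps most likely to fail**

Step 9. The Mitsunobu displacement at the hindered, cation-stabilised carbinol may be slow, may ionise (loss of stereochemical fidelity) or may give vinylogous elimination through the acidic C5 methylene. The fallback sets out from 13 and returns at 16. Compound 13 is O-formylated (HCO2H, DCC, DMAP cat., CH2Cl2, 0 °C) to (S)-[3,4-bis(benzyloxy)-5-methoxyphenyl]{4-[4-(benzyloxy)-3-methoxybenzyl]-2-oxo-2,5-dihydrofuran-3-yl}methyl formate F1. This is treated with Pd(OAc)2 and n-Bu3P in THF at 23–50 °C, where zerovalent palladium forms in situ. Oxidative addition anti to the formate, loss of CO2 and hydride transfer from palladium to the more substituted allyl terminus C4 (the palladium-catalysed formate reduction of allylic esters) should deliver hydrogen to the same face as the diazene route and give 16.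

Step 8. Facial discrimination between two unsaturated ketone substituents may be insufficient, and conjugate reduction of the doubly activated double bond may compete. The fallback sets out from 11 and returns at 13. The ketone is reduced before the lactone is unmasked, where conjugate reduction is impossible and the ortho,ortho'-disubstituted furyl group differs sharply in bulk from the unhindered aryl group. Noyori asymmetric hydrogenation (trans-RuCl2[(S)-xylbinap][(S)-daipen] or its antipode, chosen to give the S carbinol, t-BuOK cat., i-PrOH, H2 8 atm) should give (S)-[3,4-bis(benzyloxy)-5-methoxyphenyl]{4-[4-(benzyloxy)-3-methoxybenzyl]-2-ethoxyfuran-3-yl}methanol F2. Hydrolysis of the ketene acetal under buffered conditions (aqueous oxalic acid, THF, 0 °C) then gives 13.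

Step 6. The skipped ynone may isomerise to the allenyl ketone on heating, the internal alkyne may add sluggishly, or regiocontrol may erode. The fallback sets out from 2 and 5 and returns at 12, building the butenolide without a cycloaddition. Zinc insertion into 2 (Zn dust, LiCl, THF) gives [4-(benzyloxy)-3-methoxybenzyl]zinc bromide F3. Negishi coupling with commercial 3,4-dibromofuran-2(5H)-one (Pd(PPh3)4, zerovalent palladium, THF), which reacts at the more electrophilic C4–Br bond, gives 4-[4-(benzyloxy)-3-methoxybenzyl]-3-bromofuran-2(5H)-one F4. Nozaki–Hiyama–Kishi coupling of F4 with aldehyde 5 (CrCl2, NiCl2 cat., DMF) gives (±)-3-{[3,4-bis(benzyloxy)-5-methoxyphenyl](hydroxy)methyl}-4-[4-(benzyloxy)-3-methoxybenzyl]furan-2(5H)-one F5. Dess–Martin oxidation gives 12, and the route continues with step 8.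

Further compounds
F1 | step 9 | (S)-[3,4-bis(benzyloxy)-5-methoxyphenyl]{4-[4-(benzyloxy)-3-methoxybenzyl]-2-oxo-2,5-dihydrofuran-3-yl}methyl formate | O=C1OCC(Cc2ccc(OCc3ccccc3)c(OC)c2)=C1[C@@H](OC=O)c1cc(OC)c(OCc2ccccc2)c(OCc2ccccc2)c1
F2 | step 8 | (S)-[3,4-bis(benzyloxy)-5-methoxyphenyl]{4-[4-(benzyloxy)-3-methoxybenzyl]-2-ethoxyfuran-3-yl}methanol | CCOc1occ(Cc2ccc(OCc3ccccc3)c(OC)c2)c1[C@@H](O)c1cc(OC)c(OCc2ccccc2)c(OCc2ccccc2)c1
F3 | step 6 | [4-(benzyloxy)-3-methoxybenzyl]zinc bromide | COc1cc(C[Zn]Br)ccc1OCc1ccccc1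
F4 | step 6 | 4-[4-(benzyloxy)-3-methoxybenzyl]-3-bromofuran-2(5H)-one | O=C1OCC(Cc2ccc(OCc3ccccc3)c(OC)c2)=C1Br
F5 | step 6 | (±)-3-{[3,4-bis(benzyloxy)-5-methoxyphenyl](hydroxy)methyl}-4-[4-(benzyloxy)-3-methoxybenzyl]furan-2(5H)-one | O=C1OCC(Cc2ccc(OCc3ccccc3)c(OC)c2)=C1C(O)c1cc(OC)c(OCc2ccccc2)c(OCc2ccccc2)c1
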